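The dienone ring (C1 carbonyl, C2 allyl, C3, quaternary C4, C5 enol ether, C6) carries oxygen on C4 beside carbonyl-level C5: a masked α-ketol. The route therefore cuts C3–C4 and goes back to a cyclopentenone, a 4-acyl-4-hydroxy-2-allylcyclopent-2-enone whose carbinol carbon is C5 and whose side-chain ketone is C4, flanked by C8. One zinc-mediated α-ketol shift moves C3 from C5 to C4, expands the ring to six members and passes the C5 configuration on to C4. The cyclopentenol comes from a furan by oxidative opening and aldol closure, with C4 kept as a silyl carbinol until the ring is closed, so that no six-membered aldol and no epimerisation at C8 can occur.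

Key step: step 15

Remark: the atom labels of the target (ring C1–C6, chain C8 = CH–CH3 and C7 = CH2–aryl) are used for all intermediates; the target is 4R,8R; the face selection in step 9 assumes that the furyl group acts as the larger ketone substituent.

Abbreviations: Ar = 4-[(tert-butyldimethylsilyl)oxy]-3-methoxyphenyl; TBS = tert-butyldimethylsilyl; TES = triethylsilyl.

Step 1
Reactants: 1 3-bromofuran
Product: 3 3-bromo-2-methylfuran, via 3-bromo-2-furyllithium 2 (not isolated)
Conditions: LiN(iPr)2, THF, −78 °C; MeI, −78 to 0 °C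
Reagents that add atoms: iodomethane, CI
Why: Deprotonation–alkylation: the C–H between the ring oxygen and the bromine is the most acidic site and the amide base does not exchange the bromine, so the 2-lithio species should be methylated by MeI at that carbon only.

Step 2
Reactants: 4 vanillin
Product: 5 4-[(tert-butyldimethylsilyl)oxy]-3-methoxybenzaldehyde
Conditions: TBSCl, imidazole, DMF, 0 °C to rt
Reagents that add atoms: tert-butyldimethylsilyl chloride, CC(C)(C)[Si](C)(C)Cl
Why: Imidazole-promoted silyl ether formation masks the only acidic OH before the organometallic steps.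

Step 3
Reactants: 5 4-[(tert-butyldimethylsilyl)oxy]-3-methoxybenzaldehyde
Product: 6 {4-[(tert-butyldimethylsilyl)oxy]-3-methoxyphenyl}methanol
Conditions: NaBH4, MeOH–THF, 0 °C
Reagents that add atoms: none
Why: Hydride reduction of the aldehyde with NaBH4 is fast at 0 °C and should leave the aryl silyl ether intact.

Step 4
Reactants: 6 {4-[(tert-butyldimethylsilyl)oxy]-3-methoxyphenyl}methanol
Product: 7 4-[(tert-butyldimethylsilyl)oxy]-3-methoxybenzyl bromide
Conditions: CBr4, PPh3, CH2Cl2, 0 °C; used at once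
Reagents that add atoms: carbon tetrabromide, BrC(Br)(Br)Br
Why: Appel bromination converts the benzylic alcohol into the bromide under neutral conditions that spare the aryl silyl ether.

Step 5
Reactants: 8 (S)-4-benzyl-3-propanoyloxazolidin-2-one; 7 4-[(tert-butyldimethylsilyl)oxy]-3-methoxybenzyl bromide
Product: 10 (S)-4-benzyl-3-[(R)-3-Ar-2-methylpropanoyl]oxazolidin-2-one, via sodium imide Z-enolate 9 (not isolated)
Conditions: NaN(SiMe3)2, THF, −78 °C; then 7, −78 to −40 °C
Reagents that add atoms: none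
Why: Evans asymmetric alkylation: the chelated Z-enolate is shielded on one face by the benzyl group of the auxiliary, so the benzylic bromide should enter from the other face and set C8 as R.

Step 6
Reactants: 10 (S)-4-benzyl-3-[(R)-3-Ar-2-methylpropanoyl]oxazolidin-2-one
Product: 11 (R)-3-Ar-N-methoxy-N,2-dimethylpropanamide
Conditions: MeNH(OMe)·HCl, AlMe3, CH2Cl2, −15 to 0 °C; dilute HCl work-up
Reagents that add atoms: N,O-dimethylhydroxylamine hydrochloride, CNOC.Cl
Why: Weinreb transamination: the aluminium amide attacks the exocyclic imide carbonyl and releases the auxiliary without touching C8.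

Step 7
Reactants: 3 3-bromo-2-methylfuran; 11 (R)-3-Ar-N-methoxy-N,2-dimethylpropanamide
Product: 13 (R)-3-Ar-1-(4-bromo-5-methylfuran-2-yl)-2-methylpropan-1-one, via (4-bromo-5-methylfuran-2-yl)lithium 12 (not isolated)
Conditions: 3, LiN(iPr)2, THF, −78 °C; then 11, −78 to −40 °C; aq. NH4Cl
Reagents that add atoms: none
Why: Deprotonation at the only free α-position of the furan (the amide base avoids bromine–lithium exchange) is followed by Weinreb ketone synthesis, whose stable chelated adduct prevents over-addition and keeps C8 intact.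

Step 8
Reactants: 13 (R)-3-Ar-1-(4-bromo-5-methylfuran-2-yl)-2-methylpropan-1-one
Product: 14 (R)-1-(4-allyl-5-methylfuran-2-yl)-3-Ar-2-methylpropan-1-one
Conditions: allylSnBu3, Pd(PPh3)4 (5 mol%), toluene, 100 °C
Reagents that add atoms: allyltributylstannane, C=CC[Sn](CCCC)(CCCC)CCCC
Why: Stille cross-coupling of the acyl-activated bromofuran installs the allyl group without base, so C8 next to the ketone should not epimerise.

Step 9
Reactants: 14 (R)-1-(4-allyl-5-methylfuran-2-yl)-3-Ar-2-methylpropan-1-one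
Product: 15 (1S,2R)-1-(4-allyl-5-methylfuran-2-yl)-3-Ar-2-methylpropan-1-ol
Conditions: (R)-2-methyl-CBS-oxazaborolidine (20 mol%), catecholborane, toluene, −78 °C; MeOH
Reagents that add atoms: none
Why: Corey–Bakshi–Shibata reduction: the oxazaborolidine should deliver hydride to one face of the furyl ketone and set the temporary C4 carbinol as S under reagent control, catecholborane at −78 °C does not hydroborate the allyl group, and the C4 epimer is separable and can be re-oxidised to 14.

Step 10
Reactants: 15 (1S,2R)-1-(4-allyl-5-methylfuran-2-yl)-3-Ar-2-methylpropan-1-ol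
Product: 16 [(1S,2R)-1-(4-allyl-5-methylfuran-2-yl)-3-Ar-2-methylpropoxy]triethylsilane
Conditions: TESCl, imidazole, DMF, 0 °C
Reagents that add atoms: chlorotriethylsilane, CC[Si](Cl)(CC)CC
Why: Silyl ether formation keeps C4 at the carbinol level through furan opening and ring closure, so that only C5 can act as aldol acceptor and C8 is not next to a carbonyl.

Step 11
Reactants: 16 [(1S,2R)-1-(4-allyl-5-methylfuran-2-yl)-3-Ar-2-methylpropoxy]triethylsilane
Product: 17 (2R,3S,5Z)-6-allyl-1-Ar-2-methyl-3-[(triethylsilyl)oxy]oct-5-ene-4,7-dione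
Conditions: NBS, NaHCO3, acetone–H2O, −20 °C, dark; used crude
Reagents that add atoms: water, O
Why: Oxidative furan ring opening (bromination, hydration and collapse of the 2,5-dihydrofuran, as in the first stage of an Achmatowicz reaction): the electron-rich trialkylfuran should react far faster than the allyl group or the arene, and the buffer prevents Z-to-E isomerisation of the enedione.

Step 12
Reactants: 17 (2R,3S,5Z)-6-allyl-1-Ar-2-methyl-3-[(triethylsilyl)oxy]oct-5-ene-4,7-dione
Product: 19 (S)-2-allyl-4-hydroxy-4-[(1S,2R)-3-Ar-2-methyl-1-(triethylsilyloxy)propyl]cyclopent-2-en-1-one, via lithium dienolate 18 (not isolated)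
Conditions: LiN(SiMe3)2, THF, −78 °C (17 added slowly); AcOH, −78 °C
Reagents that add atoms: none
Why: Intramolecular aldol addition (the closure of furan-derived cis-enediones to 4-hydroxycyclopentenones): the kinetic lithium enolate of the methyl ketone attacks the C5 ketone held close by the Z-alkene, Felkin–Anh addition anti to the C4 silyloxy group should set C5 as S, and the 5-epimer is separable.

Step 13
Reactants: 19 (S)-2-allyl-4-hydroxy-4-[(1S,2R)-3-Ar-2-methyl-1-(triethylsilyloxy)propyl]cyclopent-2-en-1-one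
Product: 20 (S)-2-allyl-4-hydroxy-4-[(1S,2R)-3-Ar-1-hydroxy-2-methylpropyl]cyclopent-2-en-1-one
Conditions: PPTS (cat.), MeOH, rt
Reagents that add atoms: none
Why: Acid-catalysed methanolysis removes the secondary triethylsilyl ether selectively, the aryl TBS ether being far more stable to mild acid.

Step 14
Reactants: 20 (S)-2-allyl-4-hydroxy-4-[(1S,2R)-3-Ar-1-hydroxy-2-methylpropyl]cyclopent-2-en-1-one
Product: 21 (S)-2-allyl-4-hydroxy-4-[(R)-3-Ar-2-methylpropanoyl]cyclopent-2-en-1-one
Conditions: Dess–Martin periodinane, CH2Cl2, 0 °C to rt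
Reagents that add atoms: none
Why: Dess–Martin oxidation converts the secondary C4 alcohol into the ketone under neutral conditions; the tertiary C5 alcohol cannot be oxidised and C8 next to the new ketone sees no base.

Step 15
Reactants: 21 (S)-2-allyl-4-hydroxy-4-[(R)-3-Ar-2-methylpropanoyl]cyclopent-2-en-1-one
Product: 23 (R)-2-allyl-4,5-dihydroxy-4-[(R)-1-Ar-propan-2-yl]cyclohexa-2,5-dien-1-one, via diketo tautomer 22 (not isolated)
Conditions: Zn(OTf)2 (30 mol%), 4 Å molecular sieves, ClCH2CH2Cl, 60 °C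
Reagents that add atoms: none
Why: Zn(OTf)2 binds the C5 hydroxyl and the C4 acyl oxygen in a syn-periplanar five-membered chelate, the C3–C5 ring bond lies over the acyl π* orbital, and C3 shifts suprafacially to C4 while C5 becomes a ketone, which is an α-ketol (acyloin) rearrangement. The closest known reaction type is the Lewis-acid α-ketol ring expansion of 1-acylcycloalkanols to 2-hydroxy-2-alkylcycloalkanones. The six-membered ring arises by ring expansion through this 1,2-shift (C3–C4 made, C3–C5 broken), so it is not a cyclisation and no closure mode has to be met. The new stereocentre C4 is controlled by the C5 carbinol through the chelate: with O–C5–C4=O syn and C3 on the face fixed by 5S, C3 reaches one face of the acyl group and C4 should come out R, while C8 is untouched and can no longer epimerise once C4 is a carbinol. The step needs migration of vinylic C3 and not of C6, and either in preference to retro-aldol opening; C6 is the α-carbon of the C1 ketone and so a poor migrating group, and the absence of base keeps the β-hydroxy ketone closed. Enolisation of the new 1,3-dione to the vinylogous acid, together with relief of five-ring strain, makes the shift downhill.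

Step 16
Reactants: 23 (R)-2-allyl-4,5-dihydroxy-4-[(R)-1-Ar-propan-2-yl]cyclohexa-2,5-dien-1-one
Product: 24 (R)-2-allyl-4-hydroxy-5-methoxy-4-[(R)-1-Ar-propan-2-yl]cyclohexa-2,5-dien-1-one
Conditions: Me3SiCHN2, MeOH–toluene, 0 °C
Reagents that add atoms: trimethylsilyldiazomethane, C[Si](C)(C)C=[N+]=[N-]
Why: O-Methylation of a vinylogous acid with a diazoalkane: the C5 enol hydroxyl protonates the reagent and is methylated within the ion pair, the tertiary C4 alcohol is not acidic enough to react, and the C1-O-methyl regioisomer is removed by chromatography.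

Step 17
Reactants: 24 (R)-2-allyl-4-hydroxy-5-methoxy-4-[(R)-1-Ar-propan-2-yl]cyclohexa-2,5-dien-1-one
Product: 26 (R)-2-allyl-4,5-dimethoxy-4-[(R)-1-Ar-propan-2-yl]cyclohexa-2,5-dien-1-one, via potassium C4-alkoxide 25 (not isolated)
Conditions: KN(SiMe3)2, THF, −78 °C; MeOTf, −78 °C; Et3N–MeOH quench
Reagents that add atoms: methyl trifluoromethanesulfonate, COS(=O)(=O)C(F)(F)F
Why: Williamson-type O-methylation: the hindered tertiary alcohol is deprotonated selectively and the alkoxide is captured by methyl triflate at −78 °C, where neither silyl transfer from the aryl ether nor alkylation of the vinylogous ester carbonyl should compete.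

Step 18
Reactants: 26 (R)-2-allyl-4,5-dimethoxy-4-[(R)-1-Ar-propan-2-yl]cyclohexa-2,5-dien-1-one
Product: 27 (R)-2-allyl-4-[(R)-1-(4-hydroxy-3-methoxyphenyl)propan-2-yl]-4,5-dimethoxycyclohexa-2,5-dien-1-one
Conditions: Bu4NF, AcOH, THF, 0 °C
Reagents that add atoms: none
Why: Fluoride-mediated desilylation of the aryl silyl ether, buffered with acetic acid so that the phenoxide is protonated at once and the dienone sees no base.

Compound list
1 | 3-bromofuran | Brc1ccoc1 | starting material
2 | 3-bromo-2-furyllithium | [Li]c1occc1Br | intermediate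
3 | 3-bromo-2-methylfuran | Cc1occc1Br | intermediate
4 | vanillin | COc1cc(C=O)ccc1O | starting material
5 | 4-[(tert-butyldimethylsilyl)oxy]-3-methoxybenzaldehyde | COc1cc(C=O)ccc1O[Si](C)(C)C(C)(C)C | intermediate
6 | {4-[(tert-butyldimethylsilyl)oxy]-3-methoxyphenyl}methanol | COc1cc(CO)ccc1O[Si](C)(C)C(C)(C)C | intermediate
7 | 4-[(tert-butyldimethylsilyl)oxy]-3-methoxybenzyl bromide | COc1cc(CBr)ccc1O[Si](C)(C)C(C)(C)C | intermediate
8 | (S)-4-benzyl-3-propanoyloxazolidin-2-one | CCC(=O)N1[C@@H](Cc2ccccc2)COC1=O | starting material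
9 | sodium Z-enolate of 8 | C/C=C(\[O-])N1[C@@H](Cc2ccccc2)COC1=O.[Na+] | intermediate
10 | (S)-4-benzyl-3-[(R)-3-Ar-2-methylpropanoyl]oxazolidin-2-one | COc1cc(C[C@@H](C)C(=O)N2[C@@H](Cc3ccccc3)COC2=O)ccc1O[Si](C)(C)C(C)(C)C | intermediate
11 | (R)-3-Ar-N-methoxy-N,2-dimethylpropanamide | CON(C)C(=O)[C@H](C)Cc1ccc(O[Si](C)(C)C(C)(C)C)c(OC)c1 | intermediate
12 | (4-bromo-5-methylfuran-2-yl)lithium | [Li]c1cc(Br)c(C)o1 | intermediate
13 | (R)-3-Ar-1-(4-bromo-5-methylfuran-2-yl)-2-methylpropan-1-one | Cc1oc(cc1Br)C(=O)[C@H](C)Cc1ccc(O[Si](C)(C)C(C)(C)C)c(OC)c1 | intermediate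
14 | (R)-1-(4-allyl-5-methylfuran-2-yl)-3-Ar-2-methylpropan-1-one | Cc1oc(cc1CC=C)C(=O)[C@H](C)Cc1ccc(O[Si](C)(C)C(C)(C)C)c(OC)c1 | intermediate
15 | (1S,2R)-1-(4-allyl-5-methylfuran-2-yl)-3-Ar-2-methylpropan-1-ol | Cc1oc(cc1CC=C)[C@@H](O)[C@H](C)Cc1ccc(O[Si](C)(C)C(C)(C)C)c(OC)c1 | intermediate
16 | [(1S,2R)-1-(4-allyl-5-methylfuran-2-yl)-3-Ar-2-methylpropoxy]triethylsilane | Cc1oc(cc1CC=C)[C@@H](O[Si](CC)(CC)CC)[C@H](C)Cc1ccc(O[Si](C)(C)C(C)(C)C)c(OC)c1 | intermediate
17 | (2R,3S,5Z)-6-allyl-1-Ar-2-methyl-3-[(triethylsilyl)oxy]oct-5-ene-4,7-dione | CC(=O)/C(CC=C)=C\C(=O)[C@@H](O[Si](CC)(CC)CC)[C@H](C)Cc1ccc(O[Si](C)(C)C(C)(C)C)c(OC)c1 | intermediate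
18 | lithium dienolate of 17 (methyl ketone enolate) | C=C([O-])/C(CC=C)=C\C(=O)[C@@H](O[Si](CC)(CC)CC)[C@H](C)Cc1ccc(O[Si](C)(C)C(C)(C)C)c(OC)c1.[Li+] | intermediate
19 | (S)-2-allyl-4-hydroxy-4-[(1S,2R)-3-Ar-2-methyl-1-(triethylsilyloxy)propyl]cyclopent-2-en-1-one | C=CCC1=C[C@@](O)(CC1=O)[C@@H](O[Si](CC)(CC)CC)[C@H](C)Cc1ccc(O[Si](C)(C)C(C)(C)C)c(OC)c1 | intermediate
20 | (S)-2-allyl-4-hydroxy-4-[(1S,2R)-3-Ar-1-hydroxy-2-methylpropyl]cyclopent-2-en-1-one | C=CCC1=C[C@@](O)(CC1=O)[C@@H](O)[C@H](C)Cc1ccc(O[Si](C)(C)C(C)(C)C)c(OC)c1 | intermediate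
21 | (S)-2-allyl-4-hydroxy-4-[(R)-3-Ar-2-methylpropanoyl]cyclopent-2-en-1-one (key-step precursor) | C=CCC1=C[C@@](O)(CC1=O)C(=O)[C@H](C)Cc1ccc(O[Si](C)(C)C(C)(C)C)c(OC)c1 | intermediate
22 | (R)-4-allyl-6-hydroxy-6-[(R)-1-Ar-propan-2-yl]cyclohex-4-ene-1,3-dione (diketo tautomer) | C=CCC1=C[C@](O)([C@H](C)Cc2ccc(O[Si](C)(C)C(C)(C)C)c(OC)c2)C(=O)CC1=O | intermediate
23 | (R)-2-allyl-4,5-dihydroxy-4-[(R)-1-Ar-propan-2-yl]cyclohexa-2,5-dien-1-one (key-step product) | C=CCC1=C[C@](O)([C@H](C)Cc2ccc(O[Si](C)(C)C(C)(C)C)c(OC)c2)C(O)=CC1=O | intermediate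
24 | (R)-2-allyl-4-hydroxy-5-methoxy-4-[(R)-1-Ar-propan-2-yl]cyclohexa-2,5-dien-1-one | C=CCC1=C[C@](O)([C@H](C)Cc2ccc(O[Si](C)(C)C(C)(C)C)c(OC)c2)C(OC)=CC1=O | intermediate
25 | potassium C4-alkoxide of 24 | C=CCC1=C[C@]([O-])([C@H](C)Cc2ccc(O[Si](C)(C)C(C)(C)C)c(OC)c2)C(OC)=CC1=O.[K+] | intermediate
26 | (R)-2-allyl-4,5-dimethoxy-4-[(R)-1-Ar-propan-2-yl]cyclohexa-2,5-dien-1-one | C=CCC1=C[C@](OC)([C@H](C)Cc2ccc(O[Si](C)(C)C(C)(C)C)c(OC)c2)C(OC)=CC1=O | intermediate
27 | (R)-2-allyl-4-[(R)-1-(4-hydroxy-3-methoxyphenyl)propan-2-yl]-4,5-dimethoxycyclohexa-2,5-dien-1-one | C=CCC1=C[C@](OC)([C@H](C)Cc2ccc(O)c(OC)c2)C(OC)=CC1=O | target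

Total step count: 18. Longest linear sequence: 17 steps (vanillin 4 to target 27, steps 2–18).

Steps most likely to fail

Step 15. The β-hydroxy ketone may open by retro-aldol reaction, or C6 may migrate in place of C3, before the wanted shift occurs. The fallback sets out from 21 and returns at 23. The tertiary hydroxyl would be capped with TMSOTf and 2,6-lutidine to give (S)-2-allyl-4-[(R)-3-Ar-2-methylpropanoyl]-4-[(trimethylsilyl)oxy]cyclopent-2-en-1-one F1, in which retro-aldol opening is blocked. A bulky aluminium Lewis acid, MeAl(OC6H2-2,6-tBu2-4-Me)2 in CH2Cl2 at −78 to −20 °C, should then drive the same C3 shift as an α-silyloxy ketone rearrangement. Silyl transfer from the C5 oxygen to the C4 oxygen within the syn arrangement ends it and gives (R)-2-allyl-5-hydroxy-4-[(R)-1-Ar-propan-2-yl]-4-[(trimethylsilyl)oxy]cyclohexa-2,5-dien-1-one F2. Citric acid in methanol would remove the silyl group and deliver 23.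

Step 16. The ambident vinylogous acid may be methylated at the C1 oxygen instead of the C5 oxygen. The fallback sets out from 23 and returns at 24. Acid-mediated etherification under equilibrating conditions (HC(OMe)3, MeOH, catalytic camphorsulfonic acid, rt) would replace the kinetic diazoalkane methylation. The two vinylogous methyl esters interconvert under these conditions and 24 is separated. The isomer (R)-4-allyl-6-hydroxy-3-methoxy-6-[(R)-1-Ar-propan-2-yl]cyclohexa-2,4-dien-1-one F3 is resubmitted, or hydrolysed with dilute aqueous HCl in THF back to 23.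

Step 12. Face selection at C5 may be poor, the base may remove a proton from the doubly allylic CH2 instead of the methyl group, or the aldolate may revert on warming. The fallback sets out from 17 and returns at 19. The methyl ketone would be converted with TMSOTf and Et3N in CH2Cl2 at −78 °C into (2R,3S,5Z)-6-allyl-1-Ar-2-methyl-3-[(triethylsilyl)oxy]-7-[(trimethylsilyl)oxy]octa-5,7-dien-4-one F4. BF3·OEt2 in CH2Cl2 at −78 °C would close the ring by an intramolecular Mukaiyama aldol addition, the non-chelating Lewis acid keeping the Felkin–Anh sense, and aqueous work-up gives 19.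

Further compounds
F1 | step 15 | (S)-2-allyl-4-[(R)-3-Ar-2-methylpropanoyl]-4-[(trimethylsilyl)oxy]cyclopent-2-en-1-one | C=CCC1=C[C@@](O[Si](C)(C)C)(CC1=O)C(=O)[C@H](C)Cc1ccc(O[Si](C)(C)C(C)(C)C)c(OC)c1
F2 | step 15 | (R)-2-allyl-5-hydroxy-4-[(R)-1-Ar-propan-2-yl]-4-[(trimethylsilyl)oxy]cyclohexa-2,5-dien-1-one | C=CCC1=C[C@](O[Si](C)(C)C)([C@H](C)Cc2ccc(O[Si](C)(C)C(C)(C)C)c(OC)c2)C(O)=CC1=O
F3 | step 16 | (R)-4-allyl-6-hydroxy-3-methoxy-6-[(R)-1-Ar-propan-2-yl]cyclohexa-2,4-dien-1-one | C=CCC1=C[C@](O)([C@H](C)Cc2ccc(O[Si](C)(C)C(C)(C)C)c(OC)c2)C(=O)C=C1OC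
F4 | step 12 | (2R,3S,5Z)-6-allyl-1-Ar-2-methyl-3-[(triethylsilyl)oxy]-7-[(trimethylsilyl)oxy]octa-5,7-dien-4-one | C=C(O[Si](C)(C)C)/C(CC=C)=C\C(=O)[C@@H](O[Si](CC)(CC)CC)[C@H](C)Cc1ccc(O[Si](C)(C)C(C)(C)C)c(OC)c1
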